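**Retrosynthetic overview**
1. Target 14 comes from heptamethyl ether 13 by global O-demethylation; all seven phenols are carried as methyl ethers.
2. 13 comes from 1,4-diketone 3 and keto-aldehyde 10: an intermolecular aldol condensation makes C3–C4, then an intramolecular aldol onto the diaryl ketone makes C1–C2, and loss of water aromatises.
3. 3 comes from 2',4'-dimethoxyacetophenone 1 and its α-bromo derivative 2.
4. 10 comes from 6-bromoveratraldehyde 4 (as its dioxolane, by Br/Li exchange) and 4-methoxybenzaldehyde 6, followed by oxidation and acetal hydrolysis.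
5. Ring order: the four benzene rings are bought; the only ring built is the C1–C4 ring of the naphthalene, in step 6.

Assumption: the target SMILES has no stereocentre or stable stereoaxis, so the compound is achiral and "single enantiomer" is taken to mean the structure as drawn.

**Step 1**
Reactants: 1 1-(2,4-dimethoxyphenyl)ethan-1-one (2',4'-dimethoxyacetophenone); 2 2-bromo-1-(2,4-dimethoxyphenyl)ethan-1-one
Product: 3 1,4-bis(2,4-dimethoxyphenyl)butane-1,4-dione
Conditions: 1 (1.5 equiv), 2 (1.0 equiv), ZnCl2 (2 equiv), Et2NH (1.5 equiv), t-BuOH (1.5 equiv), toluene, rt, 48 h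
Reagents that add atoms: none
Why: Zinc-enolate coupling of a methyl ketone with an α-bromo ketone (net enolate α-alkylation) gives symmetrical 1,4-diaryl-1,4-diketones and avoids the Darzens and self-condensation pathways of alkali enolates; no stereocentre is formed.

**Step 2**
Reactants: 4 2-bromo-4,5-dimethoxybenzaldehyde (6-bromoveratraldehyde)
Product: 5 2-(2-bromo-4,5-dimethoxyphenyl)-1,3-dioxolane
Conditions: ethylene glycol (3 equiv), p-toluenesulfonic acid monohydrate (p-TsOH·H2O, 5 mol %), toluene, reflux, Dean–Stark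
Reagents that add atoms: ethylene glycol, OCCO
Why: Acid-catalysed acetalisation with azeotropic removal of water masks the aldehyde as a dioxolane that is inert to the organolithium chemistry of step 3.

**Step 3**
Reactants: 5 2-(2-bromo-4,5-dimethoxyphenyl)-1,3-dioxolane; 6 4-methoxybenzaldehyde
Product: 8 [2-(1,3-dioxolan-2-yl)-4,5-dimethoxyphenyl](4-methoxyphenyl)methanol (racemic), via aryllithium 7 (not isolated)
Conditions: n-BuLi (1.05 equiv), THF, −78 °C, 30 min; then 6 (1.1 equiv), −78 °C → 0 °C; then H2O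
Reagents that add atoms: none
Why: Bromine–lithium exchange at −78 °C is faster than any attack on the acetal or ethers, and the aryllithium adds 1,2 to the aldehyde (organolithium carbonyl addition); the new carbinol centre is racemic and is erased in step 4.

**Step 4**
Reactants: 8 [2-(1,3-dioxolan-2-yl)-4,5-dimethoxyphenyl](4-methoxyphenyl)methanol
Product: 9 [2-(1,3-dioxolan-2-yl)-4,5-dimethoxyphenyl](4-methoxyphenyl)methanone
Conditions: activated MnO2 (10 equiv), CH2Cl2, rt, 12 h
Reagents that add atoms: none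
Why: MnO2 oxidation of a doubly benzylic alcohol runs under neutral conditions, so the acid-labile dioxolane survives and the only stereocentre is removed.

**Step 5**
Reactants: 9 [2-(1,3-dioxolan-2-yl)-4,5-dimethoxyphenyl](4-methoxyphenyl)methanone
Product: 10 4,5-dimethoxy-2-(4-methoxybenzoyl)benzaldehyde
Conditions: 2 M aq. HCl, THF, rt, 3 h
Reagents that add atoms: water, O
Why: Acid-catalysed acetal hydrolysis frees the aldehyde while the diaryl ketone and aryl methyl ethers are untouched; because the benzylic carbon is already a ketone, no lactol can form.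

**Step 6**
Reactants: 3 1,4-bis(2,4-dimethoxyphenyl)butane-1,4-dione; 10 4,5-dimethoxy-2-(4-methoxybenzoyl)benzaldehyde
Product: 13 [6,7-dimethoxy-1-(4-methoxyphenyl)naphthalene-2,3-diyl]bis[(2,4-dimethoxyphenyl)methanone], via E-enone 11 (not isolated), via dihydronaphthalen-1-ol 12 (not isolated)
Conditions: 3 (1.0 equiv), t-BuOK (2.2 equiv), THF/t-BuOH 4:1, 0 °C; add 10 (1.0 equiv) over 1 h; then 65 °C, 6 h; H2O work-up
Reagents that add atoms: none
Why: The diketone enolate undergoes an intermolecular crossed aldol condensation with the non-enolisable aldehyde to give 11, whose remaining vinylogously activated α-CH2 adds intramolecularly to the ortho diaryl ketone (a carbocyclic Friedländer-type annulation) to give 12, and E1cB loss of water is driven by aromatisation; the symmetry of 3 removes any regiochemical question and no stereocentre survives.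

**Step 7**
Reactants: 13 [6,7-dimethoxy-1-(4-methoxyphenyl)naphthalene-2,3-diyl]bis[(2,4-dimethoxyphenyl)methanone]
Product: 14 [6,7-dihydroxy-1-(4-hydroxyphenyl)naphthalene-2,3-diyl]bis[(2,4-dihydroxyphenyl)methanone] (CNP0304576.0)
Conditions: BBr3 (1 M in CH2Cl2, 14 equiv), CH2Cl2, −78 °C → rt, 24 h; then H2O, 0 °C
Reagents that add atoms: none
Why: BBr3 cleavage of aryl methyl ethers (Lewis-acid-assisted SN2 demethylation) removes all seven methyl groups, while the non-enolisable diaryl ketones and the naphthalene core are inert; no stereocentre is involved.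

**Compound list**
1 | 1-(2,4-dimethoxyphenyl)ethan-1-one | CC(=O)c1ccc(OC)cc1OC | starting material
2 | 2-bromo-1-(2,4-dimethoxyphenyl)ethan-1-one | BrCC(=O)c1ccc(OC)cc1OC | starting material
3 | 1,4-bis(2,4-dimethoxyphenyl)butane-1,4-dione | COc1ccc(C(=O)CCC(=O)c2ccc(OC)cc2OC)c(OC)c1 | intermediate
4 | 2-bromo-4,5-dimethoxybenzaldehyde | COc1cc(Br)c(C=O)cc1OC | starting material
5 | 2-(2-bromo-4,5-dimethoxyphenyl)-1,3-dioxolane | COc1cc(Br)c(C2OCCO2)cc1OC | intermediate
6 | 4-methoxybenzaldehyde | COc1ccc(C=O)cc1 | starting material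
7 | [2-(1,3-dioxolan-2-yl)-4,5-dimethoxyphenyl]lithium | [Li]c1cc(OC)c(OC)cc1C1OCCO1 | intermediate
8 | [2-(1,3-dioxolan-2-yl)-4,5-dimethoxyphenyl](4-methoxyphenyl)methanol, racemic | COc1ccc(C(O)c2cc(OC)c(OC)cc2C2OCCO2)cc1 | intermediate
9 | [2-(1,3-dioxolan-2-yl)-4,5-dimethoxyphenyl](4-methoxyphenyl)methanone | COc1ccc(C(=O)c2cc(OC)c(OC)cc2C2OCCO2)cc1 | intermediate
10 | 4,5-dimethoxy-2-(4-methoxybenzoyl)benzaldehyde | COc1ccc(C(=O)c2cc(OC)c(OC)cc2C=O)cc1 | intermediate
11 | (2E)-2-{[4,5-dimethoxy-2-(4-methoxybenzoyl)phenyl]methylidene}-1,4-bis(2,4-dimethoxyphenyl)butane-1,4-dione | COc1ccc(C(=O)/C(CC(=O)c2ccc(OC)cc2OC)=C/c2cc(OC)c(OC)cc2C(=O)c2ccc(OC)cc2)c(OC)c1 | intermediate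
12 | [1-hydroxy-6,7-dimethoxy-1-(4-methoxyphenyl)-1,2-dihydronaphthalene-2,3-diyl]bis[(2,4-dimethoxyphenyl)methanone], racemic mixture of C1/C2 diastereomers | COc1ccc(C2(O)C(C(=O)c3ccc(OC)cc3OC)C(C(=O)c3ccc(OC)cc3OC)=Cc3cc(OC)c(OC)cc32)cc1 | intermediate
13 | [6,7-dimethoxy-1-(4-methoxyphenyl)naphthalene-2,3-diyl]bis[(2,4-dimethoxyphenyl)methanone] | COc1ccc(-c2c(C(=O)c3ccc(OC)cc3OC)c(C(=O)c3ccc(OC)cc3OC)cc3cc(OC)c(OC)cc23)cc1 | intermediate
14 | [6,7-dihydroxy-1-(4-hydroxyphenyl)naphthalene-2,3-diyl]bis[(2,4-dihydroxyphenyl)methanone] | O=C(c1ccc(O)cc1O)c1cc2cc(O)c(O)cc2c(-c2ccc(O)cc2)c1C(=O)c1ccc(O)cc1O | target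

**Totals**
Total step count: 7. Longest linear sequence: 6 steps (4 → 5 → 8 → 9 → 10 → 13 → 14); step 1 is the convergent branch.

**Three steps most likely to fail, with fallbacks**

Step 6 (double aldol annulation). The risks are base-induced rearrangement of 10 to a phthalide and a sluggish aldol onto the hindered diaryl ketone. The fallback sets out from 3 (with 10) and runs the two C–C bond formations separately. 3 is deprotonated once with LiN(i-Pr)2 in THF at −78 °C and 10 is added at that temperature, so only the aldehyde is attacked. A cold quench gives the aldol adduct 2-{[4,5-dimethoxy-2-(4-methoxybenzoyl)phenyl](hydroxy)methyl}-1,4-bis(2,4-dimethoxyphenyl)butane-1,4-dione F2 as a diastereomer mixture. MsCl/Et3N in CH2Cl2 at 0 °C converts it into the methanesulfonate [4,5-dimethoxy-2-(4-methoxybenzoyl)phenyl][1,4-bis(2,4-dimethoxyphenyl)-1,4-dioxobutan-2-yl]methyl methanesulfonate F3, and DBU eliminates this to the E-enone 11, now isolated. Ring closure of 11 is then forced by soft enolisation with TiCl4/Et3N in CH2Cl2 (0 °C → rt); the titanium enolate adds to the TiCl4-activated diaryl ketone and water is lost. The fallback comes back to the route at 13.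

Step 7 (sevenfold demethylation). The risks are incomplete cleavage and decomposition of the polyphenol under excess BBr3. The fallback sets out from 13 and works in two stages with different mechanisms. BCl3 in CH2Cl2 (−78 → 0 °C) removes only the two ketone-chelated ortho methyl groups and gives [6,7-dimethoxy-1-(4-methoxyphenyl)naphthalene-2,3-diyl]bis[(2-hydroxy-4-methoxyphenyl)methanone] F4. The five remaining unchelated methyl ethers are then cleaved by SN2 attack of NaSEt in DMF at 130 °C, and acidic work-up delivers 14.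

Step 1 (1,4-diketone formation). The risks are slow coupling or by-products from the hindered ortho-methoxy ketones. The fallback sets out from 1 and uses oxidative enolate dimerisation instead of alkylation. LiN(i-Pr)2 in THF at −78 °C gives lithium 1-(2,4-dimethoxyphenyl)ethen-1-olate F1, which is coupled with CuCl2 in DMF (−78 °C → rt) to give 3 directly, so 2 is not needed.

**Further compounds**
F1 | step 1 | lithium 1-(2,4-dimethoxyphenyl)ethen-1-olate | [Li]OC(=C)c1ccc(OC)cc1OC
F2 | step 6 | 2-{[4,5-dimethoxy-2-(4-methoxybenzoyl)phenyl](hydroxy)methyl}-1,4-bis(2,4-dimethoxyphenyl)butane-1,4-dione, racemic diastereomer mixture | COc1ccc(C(=O)C(CC(=O)c2ccc(OC)cc2OC)C(O)c2cc(OC)c(OC)cc2C(=O)c2ccc(OC)cc2)c(OC)c1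
F3 | step 6 | [4,5-dimethoxy-2-(4-methoxybenzoyl)phenyl][1,4-bis(2,4-dimethoxyphenyl)-1,4-dioxobutan-2-yl]methyl methanesulfonate, racemic diastereomer mixture | COc1ccc(C(=O)C(CC(=O)c2ccc(OC)cc2OC)C(OS(C)(=O)=O)c2cc(OC)c(OC)cc2C(=O)c2ccc(OC)cc2)c(OC)c1
F4 | step 7 | [6,7-dimethoxy-1-(4-methoxyphenyl)naphthalene-2,3-diyl]bis[(2-hydroxy-4-methoxyphenyl)methanone] | COc1ccc(-c2c(C(=O)c3ccc(OC)cc3O)c(C(=O)c3ccc(OC)cc3O)cc3cc(OC)c(OC)cc23)cc1
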